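**Retrosynthetic overview**
- The aryl allyl ether C–O bond is cut last (Mitsunobu), giving 7-hydroxy-8-methoxycoumarin (14 heavy atoms) and a TES-protected C10 epoxy allylic alcohol (13 heavy atoms plus TES).
- Coumarin half: the pyran-2-one ring is closed onto 2-methoxyresorcinol with ethyl propiolate; 2-methoxyresorcinol comes from resorcinol by directed ortho-metalation, borylation–oxidation and O-methylation.
- Side-chain half: the C4'–C5' bond, the 2'E olefin and the 5'S carbinol come from a catalytic asymmetric vinylogous Mukaiyama aldol of 3-methylbut-2-enal with the silyl dienolate of methyl 3-methylbut-2-enoate.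
- The oxirane (6'S) is then made by a matched Sharpless epoxidation of that secondary allylic alcohol.
- Ring order: benzene (bought), then pyran-2-one (step 5) and oxirane (step 8) in parallel branches, then fragment union (step 11).

Target configuration (from the SMILES): 2'E, carbinol carbon S, oxirane CH carbon S, i.e. the erythro epoxy alcohol.

Assumption: SiCl4/(R,R)-Denmark bisphosphoramide is taken to direct Re-face attack on conjugated aldehydes, so the (S,S)-catalyst is written in step 7 for Si-face attack (5S); if Mosher analysis of 16 shows the opposite sense, the antipodal catalyst is used with no other change.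

**Step 1**
Reactants: 1 resorcinol
Product: 2 1,3-bis(methoxymethoxy)benzene
Conditions: MOMCl (2.4 equiv), iPr2NEt (3 equiv), CH2Cl2, 0 °C to rt
Reagents that add atoms: chloromethyl methyl ether, COCCl
Why: Double O-alkylation of the phenols (MOM protection) installs two ortho-directing groups that flank C2.

**Step 2**
Reactants: 2 1,3-bis(methoxymethoxy)benzene
Product: 5 2,6-bis(methoxymethoxy)phenol, via aryllithium 3 (not isolated), via lithium aryltrimethoxyborate 4 (not isolated)
Conditions: n-BuLi (1.1 equiv), THF, 0 °C to rt; B(OMe)3, −78 °C to rt; AcOH (1.1 equiv), 30% H2O2, 0 °C to rt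
Reagents that add atoms: hydrogen peroxide, OO (the phenolic O); n-butyllithium, [Li]CCCC and trimethyl borate, COB(OC)OC (atoms only in 3 and 4)
Why: Directed ortho-metalation at the doubly activated C2, borylation and Hawthorne-type oxidation (aryl migration from B to O) turn that C–H into C–OH regiospecifically.

**Step 3**
Reactants: 5 2,6-bis(methoxymethoxy)phenol
Product: 6 2-methoxy-1,3-bis(methoxymethoxy)benzene
Conditions: MeI (1.5 equiv), K2CO3 (1.5 equiv), acetone, reflux
Reagents that add atoms: iodomethane, CI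
Why: Williamson O-methylation of the only free phenol.

**Step 4**
Reactants: 6 2-methoxy-1,3-bis(methoxymethoxy)benzene
Product: 7 2-methoxybenzene-1,3-diol
Conditions: conc. HCl (cat.), MeOH, 50 °C
Reagents that add atoms: none
Why: Acid-catalysed acetal methanolysis removes both MOM groups while the aryl methyl ether is inert.

**Step 5**
Reactants: 7 2-methoxybenzene-1,3-diol; 8 ethyl propiolate
Product: 10 7-hydroxy-8-methoxy-2H-chromen-2-one, via Z-cinnamate 9 (not isolated)
Conditions: Pd(OAc)2 (3 mol %), TFA/CH2Cl2, rt; 1.05 equiv of 8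
Reagents that add atoms: none
Why: Pd(II)/TFA trans-hydroarylation (Fujiwara type) of the propiolate at C4 (ortho to one OH, para to the other; C4 and C6 are equivalent) gives the Z-cinnamate, which lactonises onto the adjacent OH to close the pyran-2-one ring.

**Step 6**
Reactants: 11 methyl 3-methylbut-2-enoate
Product: 13 tert-butyl{[(1Z)-1-methoxy-3-methylbuta-1,3-dien-1-yl]oxy}dimethylsilane, via lithium dienolate 12 (not isolated)
Conditions: LDA (1.1 equiv), THF/DMPU, −78 °C; TBSCl, −78 °C to rt; distil
Reagents that add atoms: tert-butyldimethylsilyl chloride, CC(C)(C)[Si](C)(C)Cl; lithium diisopropylamide, [Li]N(C(C)C)C(C)C (Li only in 12)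
Why: Kinetic γ-deprotonation of the enoate gives the vinylogous ester enolate, and O-silylation traps it as the silyl dienol ether; its C1=C2 geometry is lost in the next step.

**Step 7**
Reactants: 13 silyl dienol ether; 14 3-methylbut-2-enal
Product: 16 methyl (2E,5S)-5-hydroxy-3,7-dimethylocta-2,6-dienoate, via trichlorosilyl ether 15 (not isolated)
Conditions: SiCl4 (1.1 equiv), (S,S)-Denmark bisphosphoramide (5 mol %; the pentamethylene-linked bis-phosphoramide of N,N'-dimethyl-1,1'-binaphthyl-2,2'-diamine), iPr2NEt (10 mol %), CH2Cl2, −78 °C; cold aqueous bicarbonate work-up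
Reagents that add atoms: silicon tetrachloride, Cl[Si](Cl)(Cl)Cl (SiCl3 only in 15; nothing remains in 16)
Why: Lewis-base-activated SiCl4 vinylogous Mukaiyama aldol: γ-attack of the s-trans dienolate through an open transition state on the Si face of the enal sets 5S and gives the 2E enoate.

**Step 8**
Reactants: 16 methyl (2E,5S)-5-hydroxy-3,7-dimethylocta-2,6-dienoate
Product: 17 methyl (2E,5S)-5-[(2S)-3,3-dimethyloxiran-2-yl]-5-hydroxy-3-methylpent-2-enoate
Conditions: Ti(OiPr)4 (0.3 equiv), L-(+)-DIPT (0.36 equiv), TBHP (1.0 equiv, anhydrous in decane), 4 Å MS, CH2Cl2, −20 °C; stop at about 95% conversion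
Reagents that add atoms: tert-butyl hydroperoxide, CC(C)(C)OO
Why: Sharpless asymmetric epoxidation in its matched kinetic-resolution mode: with L-(+)-tartrate the 5S alcohol is the fast enantiomer and receives oxygen on the face that gives the 6S, erythro epoxy alcohol, which also raises the ee; the enoate olefin has no allylic OH and is inert.

**Step 9**
Reactants: 17 epoxy alcohol
Product: 18 methyl (2E,5S)-5-[(2S)-3,3-dimethyloxiran-2-yl]-3-methyl-5-(triethylsilyloxy)pent-2-enoate
Conditions: TESCl (1.3 equiv), imidazole (2.5 equiv), DMAP (cat.), CH2Cl2, 0 °C to rt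
Reagents that add atoms: chlorotriethylsilane, CC[Si](Cl)(CC)CC
Why: Silylation of the secondary alcohol under non-Lewis-acidic conditions (no silyl triflate) protects it without opening the trisubstituted epoxide.

**Step 10**
Reactants: 18 TES-protected epoxy ester
Product: 20 (2E,5S)-5-[(2S)-3,3-dimethyloxiran-2-yl]-3-methyl-5-(triethylsilyloxy)pent-2-en-1-ol, via enal 19 (not isolated)
Conditions: DIBAL-H (2.3 equiv), CH2Cl2, −78 °C; Rochelle salt work-up
Reagents that add atoms: none
Why: DIBAL-H 1,2-reduction of the enoate to the allylic alcohol at −78 °C leaves the epoxide, silyl ether and E olefin untouched.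

**Step 11**
Reactants: 10 7-hydroxy-8-methoxy-2H-chromen-2-one; 20 allylic alcohol
Product: 22 7-{[(2E,5S)-5-[(2S)-3,3-dimethyloxiran-2-yl]-3-methyl-5-(triethylsilyloxy)pent-2-en-1-yl]oxy}-8-methoxy-2H-chromen-2-one, via oxyphosphonium salt 21 (not isolated)
Conditions: PPh3 (1.3 equiv), DIAD (1.3 equiv), THF, 0 °C to rt
Reagents that add atoms: none
Why: Mitsunobu etherification: the acidic 7-OH (pKa about 8) displaces the activated primary allylic oxygen by SN2 at a CH2 carbon, so neither stereocentre nor the olefin geometry is touched.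

**Step 12**
Reactants: 22 TES-protected coupled ether
Product: 23 7-{[(2E,5S)-5-[(2S)-3,3-dimethyloxiran-2-yl]-5-hydroxy-3-methylpent-2-en-1-yl]oxy}-8-methoxy-2H-chromen-2-one
Conditions: TBAF (1.5 equiv), AcOH (1.5 equiv), THF, 0 °C to rt
Reagents that add atoms: none
Why: Buffered fluoride desilylation frees the secondary alcohol without Payne rearrangement, epoxide opening or lactone cleavage.

**Compound list**
1 | resorcinol | Oc1cccc(O)c1 | starting material
2 | 1,3-bis(methoxymethoxy)benzene | COCOc1cccc(OCOC)c1 | intermediate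
3 | [2,6-bis(methoxymethoxy)phenyl]lithium | [Li]c1c(OCOC)cccc1OCOC | intermediate (not isolated)
4 | lithium [2,6-bis(methoxymethoxy)phenyl]trimethoxyborate | [Li+].CO[B-](OC)(OC)c1c(OCOC)cccc1OCOC | intermediate (not isolated)
5 | 2,6-bis(methoxymethoxy)phenol | COCOc1cccc(OCOC)c1O | intermediate
6 | 2-methoxy-1,3-bis(methoxymethoxy)benzene | COCOc1cccc(OCOC)c1OC | intermediate
7 | 2-methoxybenzene-1,3-diol | COc1c(O)cccc1O | intermediate
8 | ethyl propiolate | CCOC(=O)C#C | starting material
9 | ethyl (2Z)-3-(2,4-dihydroxy-3-methoxyphenyl)prop-2-enoate | CCOC(=O)/C=C\c1ccc(O)c(OC)c1O | intermediate (not isolated)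
10 | 7-hydroxy-8-methoxy-2H-chromen-2-one | COc1c(O)ccc2ccc(=O)oc12 | intermediate
11 | methyl 3-methylbut-2-enoate | COC(=O)C=C(C)C | starting material
12 | lithium 1-methoxy-3-methylbuta-1,3-dien-1-olate | [Li+].[O-]/C(OC)=C\C(C)=C | intermediate (not isolated)
13 | tert-butyl{[(1Z)-1-methoxy-3-methylbuta-1,3-dien-1-yl]oxy}dimethylsilane | CO/C(O[Si](C)(C)C(C)(C)C)=C/C(C)=C | intermediate
14 | 3-methylbut-2-enal | CC(C)=CC=O | starting material
15 | methyl (2E,5S)-3,7-dimethyl-5-(trichlorosilyloxy)octa-2,6-dienoate | COC(=O)/C=C(\C)C[C@H](O[Si](Cl)(Cl)Cl)C=C(C)C | intermediate (not isolated)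
16 | methyl (2E,5S)-5-hydroxy-3,7-dimethylocta-2,6-dienoate | COC(=O)/C=C(\C)C[C@H](O)C=C(C)C | intermediate
17 | methyl (2E,5S)-5-[(2S)-3,3-dimethyloxiran-2-yl]-5-hydroxy-3-methylpent-2-enoate | COC(=O)/C=C(\C)C[C@H](O)[C@@H]1OC1(C)C | intermediate
18 | methyl (2E,5S)-5-[(2S)-3,3-dimethyloxiran-2-yl]-3-methyl-5-(triethylsilyloxy)pent-2-enoate | COC(=O)/C=C(\C)C[C@H](O[Si](CC)(CC)CC)[C@@H]1OC1(C)C | intermediate
19 | (2E,5S)-5-[(2S)-3,3-dimethyloxiran-2-yl]-3-methyl-5-(triethylsilyloxy)pent-2-enal | O=C/C=C(\C)C[C@H](O[Si](CC)(CC)CC)[C@@H]1OC1(C)C | intermediate (not isolated)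
20 | (2E,5S)-5-[(2S)-3,3-dimethyloxiran-2-yl]-3-methyl-5-(triethylsilyloxy)pent-2-en-1-ol | OC/C=C(\C)C[C@H](O[Si](CC)(CC)CC)[C@@H]1OC1(C)C | intermediate
21 | {[(2E,5S)-5-[(2S)-3,3-dimethyloxiran-2-yl]-3-methyl-5-(triethylsilyloxy)pent-2-en-1-yl]oxy}triphenylphosphonium 8-methoxy-2-oxo-2H-chromen-7-olate | c1ccccc1[P+](c1ccccc1)(c1ccccc1)OC/C=C(\C)C[C@H](O[Si](CC)(CC)CC)[C@@H]1OC1(C)C.COc1c([O-])ccc2ccc(=O)oc12 | intermediate (not isolated)
22 | 7-{[(2E,5S)-5-[(2S)-3,3-dimethyloxiran-2-yl]-3-methyl-5-(triethylsilyloxy)pent-2-en-1-yl]oxy}-8-methoxy-2H-chromen-2-one | COc1c(OC/C=C(\C)C[C@H](O[Si](CC)(CC)CC)[C@@H]2OC2(C)C)ccc2ccc(=O)oc12 | intermediate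
23 | 7-{[(2E,5S)-5-[(2S)-3,3-dimethyloxiran-2-yl]-5-hydroxy-3-methylpent-2-en-1-yl]oxy}-8-methoxy-2H-chromen-2-one | COc1c(OC/C=C(\C)C[C@H](O)[C@@H]2OC2(C)C)ccc2ccc(=O)oc12 | target

**Totals**
Total step count: 12.
Longest linear sequence: 7 steps (steps 6–12 from 11, or steps 1–5 then 11–12 from 1).

**Three steps most likely to fail, with fallbacks**

Step 5 (hydroarylation–lactonisation on a free, very electron-rich diphenol; risk of double addition or low conversion). The fallback sets out from 6 and comes back at 10. Compound 6 is lithiated a second time (n-BuLi/TMEDA, THF, 0 °C, ortho to an OMOM group) and quenched with DMF to give 3-methoxy-2,4-bis(methoxymethoxy)benzaldehyde F1. HCl/MeOH then gives 2,4-dihydroxy-3-methoxybenzaldehyde F2. Wittig olefination with Ph3P=CHCO2Et in N,N-diethylaniline at reflux gives ethyl (2E)-3-(2,4-dihydroxy-3-methoxyphenyl)prop-2-enoate F3, which isomerises and lactonises under the same thermal conditions to 10. The pyranone ring is then built from a salicylaldehyde instead of by arene C–H addition to an alkyne.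

Step 7 (enantioselective vinylogous aldol with a hindered β,β-disubstituted enal; ee, rate and the face sense of the catalyst are the uncertainties). The fallback sets out from 13 and 14 and comes back at 17. A racemic vinylogous Mukaiyama aldol (BF3·OEt2, CH2Cl2, −78 °C) gives racemic methyl (2E)-5-hydroxy-3,7-dimethylocta-2,6-dienoate F4. F4 is then put through the Sharpless conditions of step 8 as a true kinetic resolution (stoichiometric Ti(OiPr)4/L-(+)-DIPT, 0.55 equiv TBHP, −20 °C). Only the fast 5S enantiomer is epoxidised, directly to 17; the slow-reacting methyl (2E,5R)-5-hydroxy-3,7-dimethylocta-2,6-dienoate F5 is separated by chromatography. The 5S centre then comes from resolution instead of from asymmetric C–C bond formation.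

Step 8 (Sharpless epoxidation of a secondary allylic alcohol whose olefin carries a cis methyl group; A(1,3) strain slows the matched pathway and favours the threo isomer). The fallback sets out from 16 and comes back at 18. The alcohol is silylated first (TESCl, imidazole) to methyl (2E,5S)-3,7-dimethyl-5-(triethylsilyloxy)octa-2,6-dienoate F6. F6 is epoxidised with the enantiomeric Shi ketone (L-fructose-derived), Oxone, K2CO3 buffer, Bu4NHSO4, MeCN/dimethoxymethane/water, 0 °C. The chiral dioxirane gives the 6S epoxide on the electron-rich trisubstituted olefin, reinforced by attack anti to the bulky silyloxy group in the A(1,3)-minimised conformer; the enoate is inert, and the product is 18 directly. Hydroxyl-directed metal catalysis is thereby replaced by non-directed, reagent-controlled dioxirane epoxidation.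

**Further compounds**
F1 | step 5 | 3-methoxy-2,4-bis(methoxymethoxy)benzaldehyde | COCOc1ccc(C=O)c(OCOC)c1OC
F2 | step 5 | 2,4-dihydroxy-3-methoxybenzaldehyde | COc1c(O)ccc(C=O)c1O
F3 | step 5 | ethyl (2E)-3-(2,4-dihydroxy-3-methoxyphenyl)prop-2-enoate | CCOC(=O)/C=C/c1ccc(O)c(OC)c1O
F4 | step 7 | methyl (2E)-5-hydroxy-3,7-dimethylocta-2,6-dienoate (racemic) | COC(=O)/C=C(\C)CC(O)C=C(C)C
F5 | step 7 | methyl (2E,5R)-5-hydroxy-3,7-dimethylocta-2,6-dienoate | COC(=O)/C=C(\C)C[C@@H](O)C=C(C)C
F6 | step 8 | methyl (2E,5S)-3,7-dimethyl-5-(triethylsilyloxy)octa-2,6-dienoate | COC(=O)/C=C(\C)C[C@H](O[Si](CC)(CC)CC)C=C(C)C
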